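The earlier runs and the new flask were computed with constants of no real substance; noise was put on by code.

At early times the beta run picks up speed: monomer in chains stands at 3.5% after 3.00 min and at 18.4% after 8.00 min. The questions, however, concern the end of a run.

| setting | beta | delta | summer | dawn |
|---|---|---|---|---|
| free monomer | 14 mM | 14 mM | 14 mM | 60 mM |
| initiator | 1.8 mol% | 0.6 mol% | 1.2 mol% | 1.2 mol% |
| remark | run made earlier | run made earlier |  |  |
| time |  |  | 2.0 h | 2.0 h |

| run | time / min | monomer in chains / % | free monomer / % |
|---|---|---|---|
| beta | 3.00 | 3.5 | 96.2 |
| beta | 5.00 | 8.2 | 91.6 |
| beta | 8.00 | 18.4 | 82.3 |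
| beta | 12.0 | 31.2 | 69.0 |
| beta | 20.0 | 50.3 | 49.5 |
| beta | 30.0 | 60.4 | 39.2 |
| beta | 40.0 | 63.9 | 35.3 |
| delta | 6.00 | 3.2 | 96.2 |
| delta | 12.0 | 13.5 | 86.6 |
| delta | 20.0 | 27.2 | 72.1 |
| delta | 25.0 | 34.9 | 64.5 |
| delta | 30.0 | 41.6 | 57.9 |
| delta | 40.0 | 51.8 | 48.2 |

(readings scatter by 0.3 percentage points)

- the average divides the monomer in chains by the number of chains begun, living and dead together
- the numbers in the tables scatter with a standard deviation of 0.3 percentage points
- what may be going on: initiator + monomer in chains -> spent initiator B; 2 living end -> dead end A; free monomer + initiator -> living end + monomer in chains; free monomer + living end -> monomer in chains + living end; monomer in chains + living end -> free monomer + living end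
- the earlier runs do not show the number of chains; that part of a forecast is a guess

* which of the two ends with the longer chains by the average number of monomer units in a chain (chains begun, living or dead) ("neither" if they lie within 10%) (summer / dawn / neither)
* average number of monomer units in a chain (chains begun, living or dead) at the end, summer
* average number of monomer units in a chain (chains begun, living or dead) at the end, dawn

Lower down, the 20.0 min row of the beta run sums to 99.8%, so monomer is moving between two forms. We assume that a unit leaves a living end at a rate set by [living end], whatever the chain length. Then d[free monomer]/dt = −k[living end]([free monomer] − F), where F is the floor of free monomer, the concentration at which growth and back step balance (the equilibrium monomer concentration). While [living end] holds, [free monomer] − F shrinks by one factor in each equal interval.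

Taking [living end] as steady there, we read the last beta rows: free monomer drops by 10 percentage points, then 3.9 points, a factor of 0.379. This gives the beta run a time constant of 10.3 min, as a reading, shorter than 2.0 h. Summing the remaining drops puts our reading of the floor at 32.9% of the beta charge, so F is 4.61 mM.

F is 32.9% of the summer charge but 7.68% of the dawn charge. The chains were never counted, so we guess that equal loadings begin chains in proportion to the charge and that summer and dawn both reach F. Dawn then ends longer by a factor of 1.38, which is beyond the margin of 10%.

The forecast also says dawn, with 135 for summer and 220 for dawn, and calls its constants “guesses, since chains were never counted”.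

The simulation gives dawn, with 109 for summer and 176 for dawn.

    initiator + monomer in chains → spent initiator B (k = 0.139 M⁻¹ s⁻¹)
    2 living end → dead end A (k = 0.830 M⁻¹ s⁻¹)
    free monomer + initiator → living end + monomer in chains (k = 0.0458 M⁻¹ s⁻¹)
    free monomer + living end → monomer in chains + living end, rate k4*[living end]*[free monomer] (k = 18.7 M⁻¹ s⁻¹)
    monomer in chains + living end → free monomer + living end, rate k5*[living end] as long as [monomer in chains] is above zero (k = 0.0867 s⁻¹)

In dawn, with each step taken net, monomer in chains is made 1.43 times as fast as it is used up at 0.213 h, and 1.00 times as fast at 2.00 h. Free monomer then stands at 7.73% in dawn and 33.1% in summer. The length of dawn over that of summer is 1.61, above our 1.38, and spent initiator B holds 56.7% of the initiator charged in dawn against 49.5% in summer. Our reading of F is 7.68% of a charge of 60 mM, and a flask otherwise like dawn but with 0.72 mol% of initiator ends with 7.73% free monomer and a length of 254.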